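**Plan**

1. Retrosynthesis: the O2′–C3 ketal bond is cut first (dioxane opened to a C3 dimethyl ketal and a free ring-D phenol). Next the C3–C4 bond is cut, opening ring C to a ring-B para-quinone methide that carries O3′ on C4 and a C2 ketone with a C3 dimethyl acetal. Then ring B (bonds C4a–C4b and C10–C10a), the C4–O3′ ether, and in the lower half C9′–C10′ and the C4a′–C4b′ biaryl bond.
2. Forward: rings D and F are joined and ring E is closed to give the lower phenanthrene. Its O3′ is alkylated with an alkyne that carries C1–C4. Ring B is built on that alkyne from a ring-A sulfoxonium ylide, ring C is closed by C3–C4, the dioxane is closed by ketal exchange, and the phenols are released.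
3. Enabling feature: the C9 hydroxyl of ring B is para to C4a, so C4 is a para-hydroxybenzylic carbon that two-electron oxidation turns into the electrophilic end of a quinone methide. C3 is the only enolisable carbon of the C2 ketone because C1 is quaternary. Holding C3 as a dimethyl acetal puts it at the ketal oxidation level and makes the adduct unable to β-eliminate.
4. Stereochemistry: C4 (S) comes from a chiral phosphoric acid in the ring-C closure. C3 (S) is relayed from C4 when the dioxane closes cis.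

Key step: step 17

Assumption: both halves carry phenanthrene locants (rings A–C, unprimed, for the ketone half; rings D–F, primed, for the catechol half). The sense of induction of the phosphoric acid in step 17 cannot be predicted with confidence, so the acid is taken as whichever enantiomer favours the (4S) series.

In names, Ar′ = 9-methoxy-2-(methoxymethoxy)-1,7-dimethyl-6-(triisopropylsilyloxy)phenanthren-3-yl.

**Lower half (rings D, E, F)**

Step 1
Reactants: 1 4-bromo-2,3-dimethylphenol
Product: 2 5-bromo-2-hydroxy-3,4-dimethylbenzaldehyde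
Conditions: MgCl2, Et3N, (CH2O)n, MeCN, reflux
Reagents that add atoms: paraformaldehyde (formaldehyde), C=O
Why: Magnesium-phenoxide-directed ortho-formylation (Casnati–Skattebøl) should act at the only free ortho position and so places the carbon that later becomes O3′.

Step 2
Reactants: 2 5-bromo-2-hydroxy-3,4-dimethylbenzaldehyde
Product: 3 5-bromo-2-(methoxymethoxy)-3,4-dimethylbenzaldehyde
Conditions: MOMCl, iPr2NEt, CH2Cl2, 0 °C → rt
Reagents that add atoms: chloromethyl methyl ether, COCCl
Why: O-alkylation of the phenol masks the future O2′ and so differentiates the two catechol oxygens from the outset.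

Step 3
Reactants: 3 5-bromo-2-(methoxymethoxy)-3,4-dimethylbenzaldehyde
Product: 5 5-bromo-2-(methoxymethoxy)-3,4-dimethylphenol, via aryl formate 4 (not isolated)
Conditions: mCPBA, CH2Cl2, 0 °C → rt; then Et3N, MeOH
Reagents that add atoms: meta-chloroperoxybenzoic acid, OOC(=O)c1cccc(Cl)c1
Why: Baeyer–Villiger (Dakin-type) oxidation of the ortho-alkoxy benzaldehyde should proceed with aryl migration, and methanolysis of the formate reveals O3′–H.

Step 4
Reactants: 5 5-bromo-2-(methoxymethoxy)-3,4-dimethylphenol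
Product: 6 1-(benzyloxy)-5-bromo-2-(methoxymethoxy)-3,4-dimethylbenzene
Conditions: BnBr, K2CO3, DMF, rt
Reagents that add atoms: benzyl bromide, BrCc1ccccc1
Why: Williamson benzylation gives a temporary mask for O3′ that survives the organometallic steps and is removable without touching the MOM or silyl ethers.

Step 5
Reactants: 7 4-hydroxy-3-methylbenzoic acid
Product: 8 N,N-diethyl-4-hydroxy-3-methylbenzamide
Conditions: 1,1′-carbonyldiimidazole, THF, rt; then Et2NH, 50 °C
Reagents that add atoms: diethylamine, CCNCC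
Why: Amidation through the acyl imidazolide installs the diethylamide that directs steps 7 and 9 and later becomes C9′.

Step 6
Reactants: 8 N,N-diethyl-4-hydroxy-3-methylbenzamide
Product: 9 N,N-diethyl-3-methyl-4-(triisopropylsilyloxy)benzamide
Conditions: iPr3SiCl, imidazole, DMF, rt
Reagents that add atoms: chlorotriisopropylsilane, CC(C)[Si](Cl)(C(C)C)C(C)C
Why: The bulky silyl ether protects O6′ to the end, is a poor ortho-director and is stable to alkyllithium and amide bases.

Step 7
Reactants: 9 N,N-diethyl-3-methyl-4-(triisopropylsilyloxy)benzamide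
Product: 10 [2-(diethylcarbamoyl)-4-methyl-5-(triisopropylsilyloxy)phenyl]boronic acid
Conditions: s-BuLi, TMEDA, THF, −78 °C; B(OMe)3; aq. HCl
Reagents that add atoms: trimethyl borate, COB(OC)OC; water, O
Why: Amide-directed ortho-metalation should take the ortho position that is not flanked by the methyl group, and borate trapping gives the coupling partner.

Step 8
Reactants: 6 1-(benzyloxy)-5-bromo-2-(methoxymethoxy)-3,4-dimethylbenzene; 10 [2-(diethylcarbamoyl)-4-methyl-5-(triisopropylsilyloxy)phenyl]boronic acid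
Product: 11 5′-(benzyloxy)-N,N-diethyl-4′-(methoxymethoxy)-2′,3′,4-trimethyl-5-(triisopropylsilyloxy)biphenyl-2-carboxamide
Conditions: Pd(OAc)2 (5 mol %), 2-dicyclohexylphosphino-2′,6′-dimethoxybiphenyl (10 mol %), K3PO4, toluene–H2O, 90 °C
Reagents that add atoms: none
Why: Suzuki–Miyaura coupling with a dialkylbiarylphosphine tolerates the ortho,ortho′-disubstitution and forms the C4a′–C4b′ bond.

Step 9
Reactants: 11 5′-(benzyloxy)-N,N-diethyl-4′-(methoxymethoxy)-2′,3′,4-trimethyl-5-(triisopropylsilyloxy)biphenyl-2-carboxamide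
Product: 13 3-(benzyloxy)-9-methoxy-2-(methoxymethoxy)-1,7-dimethyl-6-(triisopropylsilyloxy)phenanthrene, via 9-phenanthrol 12 (not isolated)
Conditions: LiN(iPr)2 (3 equiv), THF, 0 °C → rt; then Me2SO4, DMPU, 0 °C → rt
Reagents that add atoms: dimethyl sulfate, COS(=O)(=O)OC
Why: Directed remote metalation deprotonates the 2′-methyl next to the biaryl axis; the benzylic anion attacks the amide and loses diethylamide to give the 9-phenanthrolate (ring E), which is O-methylated in the flask by the hard electrophile before it can oxidise in air.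

Step 10
Reactants: 13 3-(benzyloxy)-9-methoxy-2-(methoxymethoxy)-1,7-dimethyl-6-(triisopropylsilyloxy)phenanthrene
Product: 14 9-methoxy-2-(methoxymethoxy)-1,7-dimethyl-6-(triisopropylsilyloxy)phenanthren-3-ol
Conditions: H2 (1 atm), Pd/C (10 wt %), EtOAc, rt
Reagents that add atoms: none
Why: Hydrogenolysis of the benzyl aryl ether frees O3′ alone, the MOM, silyl and methyl ethers being inert.

**Alkyne carrying C1–C4**

Step 11
Reactants: 15 2,2-dimethylbut-3-ynoic acid
Product: 16 6-hydroxy-3,3-dimethylhex-4-yn-2-one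
Conditions: MeLi (3.5 equiv), THF, −78 → 0 °C; (CH2O)n, 0 °C → rt; aq. HCl
Reagents that add atoms: methyllithium, [Li]C; paraformaldehyde (formaldehyde), C=O
Why: Addition of methyllithium to the lithium carboxylate stops at the gem-diolate (ketone on work-up), while the lithium acetylide formed from the terminal alkyne is hydroxymethylated by formaldehyde.

Step 12
Reactants: 16 6-hydroxy-3,3-dimethylhex-4-yn-2-one
Product: 17 4,4-dimethyl-5-oxohex-2-yn-1-yl acetate
Conditions: Ac2O, pyridine, 4-(dimethylamino)pyridine (cat.), CH2Cl2, 0 °C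
Reagents that add atoms: acetic anhydride, CC(=O)OC(C)=O
Why: Acetylation shields the primary propargylic alcohol from the oxidant of the next step.

Step 13
Reactants: 17 4,4-dimethyl-5-oxohex-2-yn-1-yl acetate
Product: 19 6-hydroxy-1,1-dimethoxy-3,3-dimethylhex-4-yn-2-one, via keto aldehyde 18 (not isolated)
Conditions: SeO2, 1,4-dioxane–H2O, 90 °C; filter; then MeOH, HCl (cat., from AcCl), 50 °C
Reagents that add atoms: selenium dioxide, O=[Se]=O; methanol, CO
Why: Riley oxidation acts on the only enolisable side of the methyl ketone, and acidic methanol then acetalises the aldehyde selectively (the ketone is flanked by a quaternary carbon) and transesterifies the acetate away.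

**Ring-A ylide**

Step 14
Reactants: 20 4-methoxy-3-methylbenzoic acid
Product: 22 2-[dimethyl(oxo)-λ6-sulfanylidene]-1-(4-methoxy-3-methylphenyl)ethan-1-one, via acid chloride 21 (not isolated)
Conditions: (COCl)2, DMF (cat.), CH2Cl2, rt; then Me3S(O)I, KOtBu, THF, reflux, 21 added at 0 °C
Reagents that add atoms: trimethylsulfoxonium iodide, C[S+](C)(C)=O.[I-]
Why: C-acylation of dimethylsulfoxonium methylide by the acid chloride (a second equivalent of ylide acting as base) gives the stable β-keto sulfoxonium ylide.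

**Union and upper half**

Step 15
Reactants: 14 9-methoxy-2-(methoxymethoxy)-1,7-dimethyl-6-(triisopropylsilyloxy)phenanthren-3-ol; 19 6-hydroxy-1,1-dimethoxy-3,3-dimethylhex-4-yn-2-one
Product: 23 1,1-dimethoxy-6-(Ar′-oxy)-3,3-dimethylhex-4-yn-2-one (aryl propargyl ether)
Conditions: PPh3, DIAD, THF, 0 °C → rt
Reagents that add atoms: none
Why: Mitsunobu etherification at the primary propargylic carbon forms the C4–O3′ bond, and because O2′ is blocked only O3′ can react, which fixes the regiochemistry of the future dioxane.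

Step 16
Reactants: 22 2-[dimethyl(oxo)-λ6-sulfanylidene]-1-(4-methoxy-3-methylphenyl)ethan-1-one; 23 1,1-dimethoxy-6-(Ar′-oxy)-3,3-dimethylhex-4-yn-2-one
Product: 24 3-[4-hydroxy-7-methoxy-6-methyl-1-(Ar′-oxymethyl)naphthalen-2-yl]-1,1-dimethoxy-3-methylbutan-2-one
Conditions: [Cp*RhCl2]2 (4 mol %), AgSbF6 (16 mol %), pivalic acid (0.5 equiv), 1,2-dichloroethane, 80 °C
Reagents that add atoms: none
Why: Carbonyl-directed C–H activation by trivalent rhodium at the less hindered ortho position, alkyne insertion with the quaternary end next to the metal and the CH2O end next to the arene, loss of dimethyl sulfoxide to a rhodium carbene, migratory insertion and tautomerisation should give the 1-naphthol with ring B fully substituted (sulfoxonium ylide–alkyne benzannulation).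

Step 17
Reactants: 24 3-[4-hydroxy-7-methoxy-6-methyl-1-(Ar′-oxymethyl)naphthalen-2-yl]-1,1-dimethoxy-3-methylbutan-2-one
Product: 27 (4S)-3,3,6-trimethoxy-1,1,7-trimethyl-2-oxo-4-(Ar′-oxy)-1,2,3,4-tetrahydrophenanthren-9-yl acetate, via quinone methide 25 (not isolated), via cyclised naphthol 26 (not isolated)
Conditions: Ag2O (3 equiv), 4 Å molecular sieves, CH2Cl2, 0 °C, filter; 3,3′-bis(2,4,6-triisopropylphenyl)-1,1′-binaphthyl-2,2′-diyl hydrogen phosphate (10 mol %, the enantiomer that gives 4S), toluene, −20 °C → rt; then Ac2O, pyridine, 4-(dimethylamino)pyridine (cat.), 0 °C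
Reagents that add atoms: acetic anhydride, CC(=O)OC(C)=O
Why: Proposed new method: Ag2O removes two electrons and two protons from the C9 phenol/C4–H2 pair to give the ring-B para-quinone methide 25, a vinylogous aryl ester whose C4 already carries O3′; the phosphoric acid hydrogen-bonds the C9 oxygen and enolises the C2 ketone toward C3 (reversible O-attack of the ketone on C4 followed by C3–H loss is an equivalent entry to the same enol, as in a Petasis–Ferrier O→C transposition), and C3 then adds to C4 with re-aromatisation of ring B. The closest known reaction types are chiral-phosphoric-acid-catalysed 1,6-additions of enols to para-quinone methides and oxidatively initiated cyclisations of benzylic ethers onto tethered enol nucleophiles. Ring C closes in the 6-(enolendo)-endo-trig mode, both C3 and C4a lying in the new ring. The new stereocentre C4 (S) is set by the phosphate, which bridges the C9 oxygen and the C2 enol hydroxyl along the C10 edge and so exposes one face of C4, while C3 is not yet stereogenic. C- over O-alkylation is secured because the O-adduct is a para-hydroxybenzylic mixed acetal that re-ionises whereas the C–C bond is irreversible, elimination is excluded because C3 is quaternary in the adduct, and the dioxane regiochemistry is secured because O2′ is blocked as its MOM ether. Acetylation in the same flask removes the para-hydroxyl assistance and so should freeze the configuration at C4.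

Step 18
Reactants: 27 (4S)-3,3,6-trimethoxy-1,1,7-trimethyl-2-oxo-4-(Ar′-oxy)-1,2,3,4-tetrahydrophenanthren-9-yl acetate
Product: 28 the corresponding O2′ phenol (MOM group removed)
Conditions: ZnBr2, n-PrSH, CH2Cl2, 0 °C
Reagents that add atoms: none
Why: Lewis-acid activation with thiol capture of the methoxymethyl cation cleaves aryl MOM ethers within minutes and leaves the acetate, silyl ether, ketal and the C4 ether untouched.

Step 19
Reactants: 28 O2′ phenol
Product: 29 (3S,4S) cis-fused dioxane, the C9 acetate and C6′ triisopropylsilyl ether of actephilol C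
Conditions: (+)-10-camphorsulfonic acid (20 mol %), toluene, 5 Å molecular sieves, 50 °C
Reagents that add atoms: none
Why: Acid-catalysed transketalisation ionises one methoxy group of the α-keto ketal and the tethered O2′–H adds to the oxocarbenium ion; the C9 acetate disfavours competing ionisation at C4, and the new stereocentre C3 (S) is dictated by C4 because the phenol can reach C3 only on the face of the pseudo-axial C4–O3′ bond, giving the cis-fused ring with an axial, anomerically stabilised methoxy group.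

Step 20
Reactants: 29 (3S,4S) cis-fused dioxane acetate silyl ether
Product: 30 actephilol C
Conditions: TBAF (3 equiv), THF–MeOH, 0 °C → rt; AcOH quench
Reagents that add atoms: none
Why: Fluoride cleaves the aryl silyl ether and, in methanol, the aryl acetate; with the dioxane closed, any reversible opening at C4 through the C9 phenoxide can only re-close to the same cis isomer.

**Compound list**

1 | 4-bromo-2,3-dimethylphenol | Cc1c(C)c(Br)ccc1O | starting material
2 | 5-bromo-2-hydroxy-3,4-dimethylbenzaldehyde | O=Cc1cc(Br)c(C)c(C)c1O | intermediate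
3 | 5-bromo-2-(methoxymethoxy)-3,4-dimethylbenzaldehyde | COCOc1c(C=O)cc(Br)c(C)c1C | intermediate
4 | 5-bromo-2-(methoxymethoxy)-3,4-dimethylphenyl formate | COCOc1c(OC=O)cc(Br)c(C)c1C | intermediate
5 | 5-bromo-2-(methoxymethoxy)-3,4-dimethylphenol | COCOc1c(O)cc(Br)c(C)c1C | intermediate
6 | 1-(benzyloxy)-5-bromo-2-(methoxymethoxy)-3,4-dimethylbenzene | COCOc1c(OCc2ccccc2)cc(Br)c(C)c1C | intermediate
7 | 4-hydroxy-3-methylbenzoic acid | Cc1cc(C(=O)O)ccc1O | starting material
8 | N,N-diethyl-4-hydroxy-3-methylbenzamide | CCN(CC)C(=O)c1ccc(O)c(C)c1 | intermediate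
9 | N,N-diethyl-3-methyl-4-(triisopropylsilyloxy)benzamide | CCN(CC)C(=O)c1ccc(O[Si](C(C)C)(C(C)C)C(C)C)c(C)c1 | intermediate
10 | [2-(diethylcarbamoyl)-4-methyl-5-(triisopropylsilyloxy)phenyl]boronic acid | CCN(CC)C(=O)c1cc(C)c(O[Si](C(C)C)(C(C)C)C(C)C)cc1B(O)O | intermediate
11 | 5′-(benzyloxy)-N,N-diethyl-4′-(methoxymethoxy)-2′,3′,4-trimethyl-5-(triisopropylsilyloxy)biphenyl-2-carboxamide | CCN(CC)C(=O)c1cc(C)c(O[Si](C(C)C)(C(C)C)C(C)C)cc1-c1cc(OCc2ccccc2)c(OCOC)c(C)c1C | intermediate
12 | 3-(benzyloxy)-2-(methoxymethoxy)-1,7-dimethyl-6-(triisopropylsilyloxy)phenanthren-9-ol | Oc1cc2c(C)c(OCOC)c(OCc3ccccc3)cc2c2cc(O[Si](C(C)C)(C(C)C)C(C)C)c(C)cc12 | intermediate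
13 | 3-(benzyloxy)-9-methoxy-2-(methoxymethoxy)-1,7-dimethyl-6-(triisopropylsilyloxy)phenanthrene | COc1cc2c(C)c(OCOC)c(OCc3ccccc3)cc2c2cc(O[Si](C(C)C)(C(C)C)C(C)C)c(C)cc12 | intermediate
14 | 9-methoxy-2-(methoxymethoxy)-1,7-dimethyl-6-(triisopropylsilyloxy)phenanthren-3-ol (Ar′–OH) | COc1cc2c(C)c(OCOC)c(O)cc2c2cc(O[Si](C(C)C)(C(C)C)C(C)C)c(C)cc12 | intermediate
15 | 2,2-dimethylbut-3-ynoic acid | C#CC(C)(C)C(=O)O | starting material
16 | 6-hydroxy-3,3-dimethylhex-4-yn-2-one | CC(=O)C(C)(C)C#CCO | intermediate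
17 | 4,4-dimethyl-5-oxohex-2-yn-1-yl acetate | CC(=O)OCC#CC(C)(C)C(C)=O | intermediate
18 | 4,4-dimethyl-5,6-dioxohex-2-yn-1-yl acetate | CC(=O)OCC#CC(C)(C)C(=O)C=O | intermediate
19 | 6-hydroxy-1,1-dimethoxy-3,3-dimethylhex-4-yn-2-one | COC(OC)C(=O)C(C)(C)C#CCO | intermediate
20 | 4-methoxy-3-methylbenzoic acid | COc1ccc(cc1C)C(=O)O | starting material
21 | 4-methoxy-3-methylbenzoyl chloride | COc1ccc(cc1C)C(Cl)=O | intermediate
22 | 2-[dimethyl(oxo)-λ6-sulfanylidene]-1-(4-methoxy-3-methylphenyl)ethan-1-one | COc1ccc(cc1C)C(=O)C=S(C)(C)=O | intermediate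
23 | 1,1-dimethoxy-6-(Ar′-oxy)-3,3-dimethylhex-4-yn-2-one | COC(OC)C(=O)C(C)(C)C#CCOc1cc2c(cc(OC)c3cc(C)c(O[Si](C(C)C)(C(C)C)C(C)C)cc23)c(C)c1OCOC | intermediate
24 | 3-[4-hydroxy-7-methoxy-6-methyl-1-(Ar′-oxymethyl)naphthalen-2-yl]-1,1-dimethoxy-3-methylbutan-2-one | COC(OC)C(=O)C(C)(C)c1cc(O)c2cc(C)c(OC)cc2c1COc1cc2c(cc(OC)c3cc(C)c(O[Si](C(C)C)(C(C)C)C(C)C)cc23)c(C)c1OCOC | intermediate
25 | 3-[7-methoxy-6-methyl-4-oxo-1-(Ar′-oxymethylidene)-1,4-dihydronaphthalen-2-yl]-1,1-dimethoxy-3-methylbutan-2-one (ring-B para-quinone methide, either alkene geometry) | COC(OC)C(=O)C(C)(C)C1=CC(=O)c2cc(C)c(OC)cc2C1=COc1cc2c(cc(OC)c3cc(C)c(O[Si](C(C)C)(C(C)C)C(C)C)cc23)c(C)c1OCOC | intermediate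
26 | (4S)-9-hydroxy-3,3,6-trimethoxy-1,1,7-trimethyl-4-(Ar′-oxy)-3,4-dihydrophenanthren-2(1H)-one | COc1cc2c3c(cc(O)c2cc1C)C(C)(C)C(=O)C(OC)(OC)[C@H]3Oc4cc5c(cc(OC)c6cc(C)c(O[Si](C(C)C)(C(C)C)C(C)C)cc56)c(C)c4OCOC | intermediate
27 | (4S)-3,3,6-trimethoxy-1,1,7-trimethyl-2-oxo-4-(Ar′-oxy)-1,2,3,4-tetrahydrophenanthren-9-yl acetate | COc1cc2c3c(cc(OC(C)=O)c2cc1C)C(C)(C)C(=O)C(OC)(OC)[C@H]3Oc4cc5c(cc(OC)c6cc(C)c(O[Si](C(C)C)(C(C)C)C(C)C)cc56)c(C)c4OCOC | intermediate
28 | (4S)-4-{[2-hydroxy-9-methoxy-1,7-dimethyl-6-(triisopropylsilyloxy)phenanthren-3-yl]oxy}-3,3,6-trimethoxy-1,1,7-trimethyl-2-oxo-1,2,3,4-tetrahydrophenanthren-9-yl acetate | COc1cc2c3c(cc(OC(C)=O)c2cc1C)C(C)(C)C(=O)C(OC)(OC)[C@H]3Oc4cc5c(cc(OC)c6cc(C)c(O[Si](C(C)C)(C(C)C)C(C)C)cc56)c(C)c4O | intermediate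
29 | (3S,4S) cis-fused dioxane: actephilol C 9-acetate 6′-triisopropylsilyl ether | COc1cc2c3c(cc(OC(C)=O)c2cc1C)C(C)(C)C(=O)[C@@]1(OC)Oc2c(cc4c(cc(OC)c5cc(C)c(O[Si](C(C)C)(C(C)C)C(C)C)cc54)c2C)O[C@@H]31 | intermediate
30 | actephilol C, (3S,4S) | COc1cc2c3c(cc(O)c2cc1C)C(C)(C)C(=O)[C@@]1(OC)Oc2c(cc4c(cc(OC)c5cc(C)c(O)cc54)c2C)O[C@@H]31 | target

**Totals and risks**

Total step count: 20. Longest linear sequence: 13 steps (steps 1–4, 8–10, 15–20).

Steps most likely to fail:

1. Step 17 (proposed new method). Facial discrimination at C4 may be poor, or enolisation may be too slow so that the quinone methide is lost to hydrolysis or oligomerisation. Fallback, setting out from 24 and returning at 30: the ring closure is run without asymmetric induction and the enantiomers are separated as covalent diastereomers. Compound 24 is oxidised with Ag2O as before and cyclised with diphenyl phosphate (10 mol %, toluene, rt) to the racemic cyclised naphthol F1. This is esterified in the same flask with (1S)-camphanic chloride and pyridine, and the (4S)-camphanate F2 is separated from the (4R)-camphanate F3 by chromatography or crystallisation. F2 then takes the place of 27: ZnBr2/n-PrSH should give the O2′ phenol camphanate F4, camphorsulfonic acid in toluene the cis-fused dioxane camphanate F5, and TBAF/AcOH followed by K2CO3 (0.2 equiv) in MeOH at 0 °C should release 30.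

2. Step 16. The newly formed para-hydroxybenzyl aryl ether or the MOM ether may be cleaved under the cationic rhodium conditions, and the large alkyne may insert slowly. Fallback, setting out from 19 and 22 and returning at 24: ring B is built before the halves are joined. Alkynol 19 is silylated (TBSCl, imidazole) to the silyl ether F6. Annulation of 22 with F6 under the conditions of step 16 should give the naphthol F7, which is acetylated (Ac2O, pyridine) to the naphthyl acetate F8. Ph3PBr2 in CH2Cl2 converts the silyl ether directly into the benzylic bromide F9. Williamson coupling with phenol 14 (Cs2CO3, acetone, 0 °C) gives the aryl ether acetate F10, and hydrazine acetate in DMF removes the aryl acetate to give 24.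

3. Step 19. Under protic acid the C4 aryl ether may ionise instead of the C3 ketal, with loss of the lower half or erosion of configuration at C4. Fallback, setting out from 28 and returning at 29: the exchange is run as an aprotic silyl-transfer ketalisation. Phenol 28 is silylated with N,O-bis(trimethylsilyl)acetamide to the O2′ trimethylsilyl ether F11. Catalytic Me3SiOTf in CH2Cl2 at −78 °C should then close the dioxane with loss of methoxytrimethylsilane, under kinetic control and without a free acid.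

**Further compounds**

F1 | step 17 | racemic 9-hydroxy-3,3,6-trimethoxy-1,1,7-trimethyl-4-(Ar′-oxy)-3,4-dihydrophenanthren-2(1H)-one | COc1cc2c3c(cc(O)c2cc1C)C(C)(C)C(=O)C(OC)(OC)C3Oc4cc5c(cc(OC)c6cc(C)c(O[Si](C(C)C)(C(C)C)C(C)C)cc56)c(C)c4OCOC
F2 | step 17 | (1S)-camphanate of (4S)-26 | COc1cc2c3c(cc(OC(=O)[C@@]45CC[C@@](C)(C(=O)O4)C5(C)C)c2cc1C)C(C)(C)C(=O)C(OC)(OC)[C@H]3Oc4cc5c(cc(OC)c6cc(C)c(O[Si](C(C)C)(C(C)C)C(C)C)cc56)c(C)c4OCOC
F3 | step 17 | (1S)-camphanate of the (4R) enantiomer of 26 | COc1cc2c3c(cc(OC(=O)[C@@]45CC[C@@](C)(C(=O)O4)C5(C)C)c2cc1C)C(C)(C)C(=O)C(OC)(OC)[C@@H]3Oc4cc5c(cc(OC)c6cc(C)c(O[Si](C(C)C)(C(C)C)C(C)C)cc56)c(C)c4OCOC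
F4 | step 17 | (1S)-camphanate analogue of 28 (O2′ phenol) | COc1cc2c3c(cc(OC(=O)[C@@]45CC[C@@](C)(C(=O)O4)C5(C)C)c2cc1C)C(C)(C)C(=O)C(OC)(OC)[C@H]3Oc4cc5c(cc(OC)c6cc(C)c(O[Si](C(C)C)(C(C)C)C(C)C)cc56)c(C)c4O
F5 | step 17 | (1S)-camphanate analogue of 29 (cis-fused dioxane) | COc1cc2c3c(cc(OC(=O)[C@@]45CC[C@@](C)(C(=O)O4)C5(C)C)c2cc1C)C(C)(C)C(=O)[C@@]1(OC)Oc2c(cc4c(cc(OC)c5cc(C)c(O[Si](C(C)C)(C(C)C)C(C)C)cc54)c2C)O[C@@H]31
F6 | step 16 | 6-(tert-butyldimethylsilyloxy)-1,1-dimethoxy-3,3-dimethylhex-4-yn-2-one | COC(OC)C(=O)C(C)(C)C#CCO[Si](C)(C)C(C)(C)C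
F7 | step 16 | 3-[1-(tert-butyldimethylsilyloxymethyl)-4-hydroxy-7-methoxy-6-methylnaphthalen-2-yl]-1,1-dimethoxy-3-methylbutan-2-one | COC(OC)C(=O)C(C)(C)c1cc(O)c2cc(C)c(OC)cc2c1CO[Si](C)(C)C(C)(C)C
F8 | step 16 | 4-(tert-butyldimethylsilyloxymethyl)-3-(4,4-dimethoxy-2-methyl-3-oxobutan-2-yl)-6-methoxy-7-methylnaphthalen-1-yl acetate | COC(OC)C(=O)C(C)(C)c1cc(OC(C)=O)c2cc(C)c(OC)cc2c1CO[Si](C)(C)C(C)(C)C
F9 | step 16 | 4-(bromomethyl)-3-(4,4-dimethoxy-2-methyl-3-oxobutan-2-yl)-6-methoxy-7-methylnaphthalen-1-yl acetate | COC(OC)C(=O)C(C)(C)c1cc(OC(C)=O)c2cc(C)c(OC)cc2c1CBr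
F10 | step 16 | 3-(4,4-dimethoxy-2-methyl-3-oxobutan-2-yl)-6-methoxy-7-methyl-4-(Ar′-oxymethyl)naphthalen-1-yl acetate | COC(OC)C(=O)C(C)(C)c1cc(OC(C)=O)c2cc(C)c(OC)cc2c1COc1cc2c(cc(OC)c3cc(C)c(O[Si](C(C)C)(C(C)C)C(C)C)cc23)c(C)c1OCOC
F11 | step 19 | O2′ trimethylsilyl ether of 28 | COc1cc2c3c(cc(OC(C)=O)c2cc1C)C(C)(C)C(=O)C(OC)(OC)[C@H]3Oc4cc5c(cc(OC)c6cc(C)c(O[Si](C(C)C)(C(C)C)C(C)C)cc56)c(C)c4O[Si](C)(C)C
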